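## The problem

Target 13 is an isoflavone: benzene ring A is fused through C4a–C8a to the 4-pyranone ring C, and aryl ring B sits on C3. It has no stereocentre, so the difficulty lies in where the bonds are made and in what the functional groups tolerate. Ring A carries free hydroxyls at C5 and C7 while ring B carries a methyl ether at C4', so the masks on the ring A oxygens must be removable without touching an aryl methyl ether. The 3-methylbut-2-enyl chain at C3' is the fragile group: acid protonates its trisubstituted alkene to a tertiary cation, and hydrogenolysis saturates it, so it cannot be present during an acid-mediated ring closure or a Lewis-acid deprotection. The pyranone is electrophilic at C2 and opens with hydroxide or alkoxide, which limits strong base late in the route. The one geometric element on the way is the C=C bond of an open-chain acrylic acid, which must hold the carboxyl cis to the aryloxy group for ring C to close. The feature that makes the chosen closure possible is ring A itself: it is a phloroglucinol unit, and C4a lies ortho to O1 and O5 and para to O7. In the open-chain precursor the two carbons ortho to the ether oxygen are equivalent by symmetry, so acylation at C4a has no regiochemical choice.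

## Retrosynthesis

13 ⇒ 11 + 12. The bond between C3' and the allylic CH2 is cut first. The side chain cannot travel through the acid steps that build and unmask the chromone, so it is added last to bromide 11 from stannane 12. The bromine is an inert placeholder that is already present in the purchased acid 1. The forward coupling has to work at an electron-rich, ortho-methoxy aryl bromide, deliver the linear allyl isomer and tolerate two free phenols.

11 ⇒ 10. The two O–CH2Ph bonds are cut. Methyl ethers on ring A could not be told apart from the 4'-methoxy group, and acetal protecting groups would not survive the acylation, whereas benzyl ethers come with the purchased phenol 6. The cleavage must spare the C–Br bond, the C2=C3 double bond and the methyl ether. That excludes hydrogenolysis and points to a boron Lewis acid with a cation scavenger, used before the prenyl group exists.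

10 ⇒ 8 (through 9). This is the strategic cut, C4–C4a. A cut at O1–C2 and C2–C3 would need an intermolecular acylation of an unsymmetrical protected ring A followed by a one-carbon insertion. A cut at C3–C1' would need a 3-halochromone and a boron partner on a ring B that already carries a bromide. Opening C4–C4a instead gives acid 8, in which ring A is a symmetric 3,5-dioxygenated phenoxy group. This removes one ring and one skeletal bond and leaves no regiochemical question. The forward reaction must activate the carboxyl (as mixed anhydride 9) mildly enough to keep the benzyl ethers and the aryl vinyl ether, with the acyl carbon cis to the aryloxy group.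

8 ⇒ 7 ⇒ 5 + 6. After ester hydrolysis (8 from 7), the vinyl ether C–O bond, the future O1–C2, is cut. This divides the molecule into two halves of similar size, phenol 6 and enol sulfonate 5. The substitution is run on the ester, because a carboxylate would deactivate the acceptor. It must occur at oxygen of the phenoxide and keep the alkene geometry, and the hydrolysis that follows must not displace the phenoxide again.

5 ⇒ 4 ⇒ 2 + 3. The O–S bond of the sulfonate and then the bond between the α-carbon and the formyl carbon (the future C2–C3) are cut. The formyl carbon comes from methyl formate 3 in a crossed Claisen condensation in which only 2 can enolise and only 3 can act as the electrophile. The sulfonylation of enol 4 fixes the geometry.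

2 ⇒ 1. The methyl ester is traced to the purchased arylacetic acid 1, so all of ring B with its methoxy group and bromine comes from one starting material.

## Roads not taken

Alternative 1: The carbonyl carbon C4 is disconnected from both neighbours, C3 and C4a. In the forward step Pd(PPh3)4 (zerovalent palladium) with LiCl would join enol triflate A2, carbon monoxide A4 and arylstannane A3 to the aryl vinyl ketone A1.
- Merits: two skeletal bonds form in one operation, the assembly is convergent, the position of tin fixes the ring A regiochemistry, and the prenyl group travels from the start under neutral conditions.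
- Weak points: transmetalation of the 2,6-dioxygenated A3 is slow, so direct coupling without carbonyl insertion competes. A1 is still far from the target: the methoxymethyl groups must be removed with acid in the presence of the prenyl group. Ring C then closes by conjugate addition only at the isoflavanone oxidation level, and the dehydrogenation must spare the prenyl group and a free phloroglucinol ring.
- Comparison: this road is more convergent and needs no late functionalisation of ring B, and in that respect it is better. The chosen plan sets against it that ring closure gives the pyranone directly at the right oxidation level, and that prenylated material sees only one neutral step. Both roads use an organotin reagent.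

Alternative 2: Ring B is built last, by cutting C2'–C3' and C5'–C6'. With KOtBu the two α-carbons of ketone A6 would condense with the two termini of the chromone-bearing vinamidinium salt A7, both amine groups would be lost, and phenol A5 would result.
- Merits: the prenyl group comes from a cheap ketone, its position is fixed by the constitution of A6, and no cross-coupling, no tin and no question of linear versus branched allyl transfer arises. In these respects the road is superior.
- Weak points: A7 needs several steps of Vilsmeier-type chemistry on a chromone-3-acetic acid. The pyranone C2 of A7 is exposed to tert-butoxide, to the enolate of A6 and to the released amine, all of which can open ring C. A5 still needs methylation at O4' and removal of two allyl groups.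
- Comparison: the chosen plan is shorter, forms the pyranone late and under acid, where it is stable, and never exposes it to strong base. It pays for this with a late Stille coupling.

Alternative 3: Ring C is opened at O1–C8a. With K2CO3 in DMF the enol oxygen of formyl ketone A9 would displace an ortho fluoride and give the difluoroisoflavone A8.
- Merits: the closure is a mild, base-mediated aromatic substitution activated by the ketone, the two ortho fluorides are equivalent, and the prenyl group tolerates the conditions, so ring B can be complete from the start. As a ring closure it is at least as good as an acylation.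
- Weak points: A8 has fluorine where the target has hydroxyl. Two further substitutions by oxygen nucleophiles are needed, the second on a ring already deactivated by the first donor. The pyranone C2 competes as an electrophile, and the oxygen substituents must then be unmasked in the presence of the prenyl group.
- Comparison: the chosen plan has all three ring A oxygens in place from the first intermediate, so no C–F to C–O exchange is needed. It accepts an acid-mediated closure and a placeholder bromine in exchange.

Key step: step 6

Assumption: compounds 1, 3, 6 and 12 are taken as purchasable, and the α-formyl ester 4 is drawn as its hydrogen-bonded Z enol, the tautomer that is sulfonylated in step 3.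

## Route

Step 1
Reactants: 1 2-(3-bromo-4-methoxyphenyl)acetic acid
Product: 2 methyl 2-(3-bromo-4-methoxyphenyl)acetate
Conditions: MeOH, H2SO4 (cat.), reflux
Reagents that add atoms: methanol, CO
Why: Fischer esterification of an unhindered arylacetic acid; the aryl bromide and the methyl ether are inert to hot acidic methanol.

Step 2
Reactants: 2 methyl 2-(3-bromo-4-methoxyphenyl)acetate; 3 methyl formate
Product: 4 methyl (Z)-2-(3-bromo-4-methoxyphenyl)-3-hydroxyacrylate (enol form of the α-formyl ester)
Conditions: NaH, THF, 0 °C to rt; then aq. HCl
Reagents that add atoms: none
Why: Crossed Claisen formylation in which only 2 can enolise and only 3 is electrophilic; deprotonation of the product to its stabilised enolate drives the equilibrium, and acidification should give the chelated Z enol.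

Step 3
Reactants: 4 methyl (Z)-2-(3-bromo-4-methoxyphenyl)-3-hydroxyacrylate
Product: 5 methyl (Z)-2-(3-bromo-4-methoxyphenyl)-3-(tosyloxy)acrylate
Conditions: TsCl, N-methylimidazole, LiOH, toluene, 0 °C to rt
Reagents that add atoms: p-toluenesulfonyl chloride, Cc1ccc(cc1)S(=O)(=O)Cl
Why: O-sulfonylation of the enolate by the N-sulfonylimidazolium species; lithium should hold the enolate oxygen and the ester carbonyl on the same side, so the Z enol tosylate (sulfonate cis to the ester) is expected to predominate.

Step 4
Reactants: 5 methyl (Z)-2-(3-bromo-4-methoxyphenyl)-3-(tosyloxy)acrylate; 6 3,5-bis(benzyloxy)phenol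
Product: 7 methyl (Z)-3-[3,5-bis(benzyloxy)phenoxy]-2-(3-bromo-4-methoxyphenyl)acrylate
Conditions: K2CO3, MeCN, rt to 50 °C
Reagents that add atoms: none
Why: Nucleophilic vinylic substitution by addition–elimination: the phenoxide adds to the β-carbon of the acrylate and the ester-stabilised carbanion expels tosylate, a good leaving group, faster than it rotates, so retention of the Z geometry is expected; a polar aprotic solvent and a potassium counter-ion favour attack through oxygen.

Step 5
Reactants: 7 methyl (Z)-3-[3,5-bis(benzyloxy)phenoxy]-2-(3-bromo-4-methoxyphenyl)acrylate
Product: 8 (Z)-3-[3,5-bis(benzyloxy)phenoxy]-2-(3-bromo-4-methoxyphenyl)acrylic acid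
Conditions: LiOH, THF/H2O, 0 °C to rt; then dil. HCl, 0 °C
Reagents that add atoms: water, O (delivered as hydroxide from LiOH)
Why: Saponification by acyl–oxygen cleavage, as is routine for 3-aryloxyacrylic esters on the way to chromones; methanol is left out as co-solvent so that no alkoxide is available to exchange with the aryloxy group.

Step 6
Reactants: 8 (Z)-3-[3,5-bis(benzyloxy)phenoxy]-2-(3-bromo-4-methoxyphenyl)acrylic acid
Product: 10 5,7-bis(benzyloxy)-3-(3-bromo-4-methoxyphenyl)-4H-chromen-4-one, via mixed trifluoroacetic anhydride 9 (not isolated)
Conditions: TFAA (1.2 equiv), CH2Cl2, 0 °C to rt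
Reagents that add atoms: trifluoroacetic anhydride, O=C(OC(=O)C(F)(F)F)C(F)(F)F (its trifluoroacetyl group sits in intermediate 9 only; no atom of it remains in 10)
Why: Trifluoroacetic anhydride converts the acid into mixed anhydride 9, which with the liberated trifluoroacetic acid is in equilibrium with an acylium trifluoroacetate ion pair; such mixed anhydrides transfer the non-fluorinated acyl group. The acyl carbon, held cis to the aryloxy group on the Z alkene, is attacked by the ring A carbon ortho to the vinyl ether oxygen, and loss of a proton restores the aromatic ring; this is an intramolecular Friedel–Crafts acylation, the known passage from 3-aryloxyacrylic acids to chromones. Ring C closes in a six-membered exo mode at the acyl carbon (exo-trig on the anhydride carbonyl, exo-dig if the free acylium ion reacts) and the C4–C4a bond is formed. No stereocentre is created. The step needs site selectivity on ring A only, and the substrate secures it: the two carbons ortho to the ether oxygen are equivalent by symmetry and each is activated by all three oxygens, the para carbon cannot be reached, and attack on ring B would require a four-membered ring. Should some E acid be present, donation from the β-oxygen into the acylium ion lowers the C2–C3 bond order and reversible protonation at the α-carbon allows rotation, so both geometries should converge on 10. The benzyl ethers and the aryl bromide are inert to the anhydride and trifluoroacetic acid at room temperature, which is why bromine stands in for the acid-labile prenyl group. Once acylated, ring A is deactivated by the new carbonyl group, so a second acylation is not expected.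

Step 7
Reactants: 10 5,7-bis(benzyloxy)-3-(3-bromo-4-methoxyphenyl)-4H-chromen-4-one
Product: 11 3-(3-bromo-4-methoxyphenyl)-5,7-dihydroxy-4H-chromen-4-one
Conditions: BCl3, pentamethylbenzene, CH2Cl2, −78 °C
Reagents that add atoms: none
Why: Lewis-acid cleavage of aryl benzyl ethers; pentamethylbenzene traps the benzyl cation and so prevents C-benzylation of the phloroglucinol ring. The 4'-methyl ether has no neighbouring carbonyl to chelate boron and should survive at low temperature, and the C–Br bond and the C2=C3 double bond, both at risk under hydrogenolysis, are untouched.

Step 8
Reactants: 11 3-(3-bromo-4-methoxyphenyl)-5,7-dihydroxy-4H-chromen-4-one; 12 tributyl(3-methylbut-2-enyl)stannane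
Product: 13 5,7-dihydroxy-3-[4-methoxy-3-(3-methylbut-2-enyl)phenyl]-4H-chromen-4-one (the target)
Conditions: Pd(PPh3)4, DMF, 100 °C
Reagents that add atoms: none
Why: Stille coupling; after oxidative addition and allyl transfer from tin, the allylpalladium intermediate should eliminate reductively at its less substituted terminus and give the linear 3-methylbut-2-enyl arene. The neutral, base-free conditions tolerate the free phenols and the pyranone.

## Compound list

1 | 2-(3-bromo-4-methoxyphenyl)acetic acid | COc1ccc(CC(=O)O)cc1Br | starting material
2 | methyl 2-(3-bromo-4-methoxyphenyl)acetate | COC(=O)Cc1ccc(OC)c(Br)c1 | intermediate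
3 | methyl formate | COC=O | starting material
4 | methyl (Z)-2-(3-bromo-4-methoxyphenyl)-3-hydroxyacrylate | COC(=O)/C(=C\O)c1ccc(OC)c(Br)c1 | intermediate
5 | methyl (Z)-2-(3-bromo-4-methoxyphenyl)-3-(tosyloxy)acrylate | COC(=O)/C(=C\OS(=O)(=O)c1ccc(C)cc1)c1ccc(OC)c(Br)c1 | intermediate
6 | 3,5-bis(benzyloxy)phenol | Oc1cc(OCc2ccccc2)cc(OCc2ccccc2)c1 | starting material
7 | methyl (Z)-3-[3,5-bis(benzyloxy)phenoxy]-2-(3-bromo-4-methoxyphenyl)acrylate | COC(=O)/C(=C\Oc1cc(OCc2ccccc2)cc(OCc2ccccc2)c1)c1ccc(OC)c(Br)c1 | intermediate
8 | (Z)-3-[3,5-bis(benzyloxy)phenoxy]-2-(3-bromo-4-methoxyphenyl)acrylic acid | OC(=O)/C(=C\Oc1cc(OCc2ccccc2)cc(OCc2ccccc2)c1)c1ccc(OC)c(Br)c1 | intermediate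
9 | (Z)-3-[3,5-bis(benzyloxy)phenoxy]-2-(3-bromo-4-methoxyphenyl)acrylic trifluoroacetic anhydride (not isolated) | O=C(OC(=O)/C(=C\Oc1cc(OCc2ccccc2)cc(OCc2ccccc2)c1)c1ccc(OC)c(Br)c1)C(F)(F)F | intermediate
10 | 5,7-bis(benzyloxy)-3-(3-bromo-4-methoxyphenyl)-4H-chromen-4-one (5,7-bis(benzyloxy)-3'-bromo-4'-methoxyisoflavone) | COc1ccc(-c2coc3cc(OCc4ccccc4)cc(OCc4ccccc4)c3c2=O)cc1Br | intermediate
11 | 3-(3-bromo-4-methoxyphenyl)-5,7-dihydroxy-4H-chromen-4-one (3'-bromo-5,7-dihydroxy-4'-methoxyisoflavone) | COc1ccc(-c2coc3cc(O)cc(O)c3c2=O)cc1Br | intermediate
12 | tributyl(3-methylbut-2-enyl)stannane | CC(C)=CC[Sn](CCCC)(CCCC)CCCC | starting material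
13 | 5,7-dihydroxy-3-[4-methoxy-3-(3-methylbut-2-enyl)phenyl]-4H-chromen-4-one | COc1ccc(-c2coc3cc(O)cc(O)c3c2=O)cc1CC=C(C)C | target

## Step count and least certain steps

Total step count: 8. Longest linear sequence: 8 steps, from acid 1 to target 13; compounds 3, 6 and 12 enter as purchased partners.

Step 6 (key step). Three things may go wrong.
- Ring closure may be slow, so that the activated acid acylates ring A of a second molecule, or the excess anhydride trifluoroacetylates the very electron-rich ring A.
- The acidic medium may cause loss or migration of benzyl groups.
- If the acid arrives as the E isomer, equilibration to the reactive geometry may be incomplete.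

Fallback: the pyranone is built on the other side of the carbonyl group. The route is left at acid 1, which is condensed with benzene-1,3,5-triol in BF3·OEt2 at about 85 °C. This Friedel–Crafts C-acylation has no regiochemical choice on the symmetric triol and should give 2-(3-bromo-4-methoxyphenyl)-1-(2,4,6-trihydroxyphenyl)ethan-1-one F1. Treatment of F1 with N,N-dimethylformamide, methanesulfonyl chloride and BF3·OEt2 inserts the C2 carbon and closes ring C. This returns to the route at compound 11, so steps 2 to 7 are not needed.

Step 4. Three things may go wrong.
- The ambident phenoxide may attack through a ring carbon instead of oxygen.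
- The phenoxide may attack at sulfur, giving sulfonyl transfer back to enol 4.
- Reversible addition of phenoxide to the product may erode the alkene geometry.

Fallback: the sulfonate is replaced by a halide, and the anionic substitution by an amine-relayed one. The fallback starts from enol 4, which with oxalyl chloride and catalytic N,N-dimethylformamide in CH2Cl2 should give methyl (Z)-2-(3-bromo-4-methoxyphenyl)-3-chloroacrylate F2; either geometric isomer would serve. F2 is then treated with phenol 6 and DABCO in MeCN. The amine activates the β-carbon by reversible addition–elimination and the neutral phenol enters through oxygen. This returns to the route at compound 7.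

Step 5. Hydroxide may add to the β-carbon instead of the ester carbonyl and expel the phenoxide, which would take the material back to 4 and 6.

Fallback: the carboxyl is carried as an allyl ester, which is removed without any oxygen nucleophile. The fallback starts from acid 1.
- Allyl bromide and K2CO3 in DMF should give allyl 2-(3-bromo-4-methoxyphenyl)acetate F3.
- NaH and allyl formate in THF should give allyl (Z)-2-(3-bromo-4-methoxyphenyl)-3-hydroxyacrylate F4.
- TsCl, N-methylimidazole and LiOH should give allyl (Z)-2-(3-bromo-4-methoxyphenyl)-3-(tosyloxy)acrylate F5.
- Phenol 6 and K2CO3 in MeCN should give allyl (Z)-3-[3,5-bis(benzyloxy)phenoxy]-2-(3-bromo-4-methoxyphenyl)acrylate F6.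
- Pd(PPh3)4 and morpholine in THF at room temperature transfer the allyl group to the amine. At this temperature the electron-rich aryl bromide should not undergo oxidative addition.

This returns to the route at compound 8.

Step 8. Three things may go wrong.
- Allyl transfer may leak to the branched 1,1-dimethylallyl isomer.
- Oxidative addition to the electron-rich, ortho-methoxy aryl bromide may be slow.
- The acidic phenols may protodestannylate the reagent.

Fallback: the chain is installed in two stages, which removes the regiochemical question. Starting from bromide 11, Stille coupling with allyltributylstannane (Pd(PPh3)4, DMF, 100 °C) should give 3-(3-allyl-4-methoxyphenyl)-5,7-dihydroxy-4H-chromen-4-one F7. An unsubstituted allyl group has no branched alternative. Cross-metathesis of F7 with an excess of 2-methylbut-2-ene and the second-generation Grubbs catalyst in CH2Cl2 then converts the terminal alkene into the trisubstituted one. This returns to the route at the target 13.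

## Further compounds

F1 | step 6 | 2-(3-bromo-4-methoxyphenyl)-1-(2,4,6-trihydroxyphenyl)ethan-1-one | COc1ccc(CC(=O)c2c(O)cc(O)cc2O)cc1Br
F2 | step 4 | methyl (Z)-2-(3-bromo-4-methoxyphenyl)-3-chloroacrylate | COC(=O)/C(=C\Cl)c1ccc(OC)c(Br)c1
F3 | step 5 | allyl 2-(3-bromo-4-methoxyphenyl)acetate | C=CCOC(=O)Cc1ccc(OC)c(Br)c1
F4 | step 5 | allyl (Z)-2-(3-bromo-4-methoxyphenyl)-3-hydroxyacrylate | C=CCOC(=O)/C(=C\O)c1ccc(OC)c(Br)c1
F5 | step 5 | allyl (Z)-2-(3-bromo-4-methoxyphenyl)-3-(tosyloxy)acrylate | C=CCOC(=O)/C(=C\OS(=O)(=O)c1ccc(C)cc1)c1ccc(OC)c(Br)c1
F6 | step 5 | allyl (Z)-3-[3,5-bis(benzyloxy)phenoxy]-2-(3-bromo-4-methoxyphenyl)acrylate | C=CCOC(=O)/C(=C\Oc1cc(OCc2ccccc2)cc(OCc2ccccc2)c1)c1ccc(OC)c(Br)c1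
F7 | step 8 | 3-(3-allyl-4-methoxyphenyl)-5,7-dihydroxy-4H-chromen-4-one | COc1ccc(-c2coc3cc(O)cc(O)c3c2=O)cc1CC=C
A1 | alternative 1 | 2-[4-methoxy-3-(3-methylbut-2-enyl)phenyl]-1-[2,4,6-tris(methoxymethoxy)phenyl]prop-2-en-1-one | C=C(C(=O)c1c(OCOC)cc(OCOC)cc1OCOC)c1ccc(OC)c(CC=C(C)C)c1
A2 | alternative 1 | 1-[4-methoxy-3-(3-methylbut-2-enyl)phenyl]vinyl trifluoromethanesulfonate | C=C(OS(=O)(=O)C(F)(F)F)c1ccc(OC)c(CC=C(C)C)c1
A3 | alternative 1 | tributyl[2,4,6-tris(methoxymethoxy)phenyl]stannane | COCOc1cc(OCOC)c([Sn](CCCC)(CCCC)CCCC)c(OCOC)c1
A4 | alternative 1 | carbon monoxide | [C-]#[O+]
A5 | alternative 2 | 5,7-bis(allyloxy)-3-[4-hydroxy-3-(3-methylbut-2-enyl)phenyl]-4H-chromen-4-one | C=CCOc1cc(OCC=C)c2c(c1)occ(-c1ccc(O)c(CC=C(C)C)c1)c2=O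
A6 | alternative 2 | 6-methylhept-5-en-2-one | CC(=O)CCC=C(C)C
A7 | alternative 2 | 2-[5,7-bis(allyloxy)-4-oxo-4H-chromen-3-yl]-1,3-bis(dimethylamino)trimethinium hexafluorophosphate | C=CCOc1cc(OCC=C)c2c(c1)occ(C(\C=[N+](C)C)=C/N(C)C)c2=O.F[P-](F)(F)(F)(F)F
A8 | alternative 3 | 5,7-difluoro-3-[4-methoxy-3-(3-methylbut-2-enyl)phenyl]-4H-chromen-4-one | COc1ccc(-c2coc3cc(F)cc(F)c3c2=O)cc1CC=C(C)C
A9 | alternative 3 | (Z)-3-hydroxy-2-[4-methoxy-3-(3-methylbut-2-enyl)phenyl]-1-(2,4,6-trifluorophenyl)prop-2-en-1-one | O/C=C(/c1ccc(OC)c(CC=C(C)C)c1)C(=O)c1c(F)cc(F)cc1F
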